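**Plan** (chromene numbering: O1, C2, C3, C4, C4a, C5–C8, C8a)

- Cuts, in retrosynthetic order: the acid is unmasked from an enol δ-lactone; the lactone is cut at C6–CH(n-Pr) and O5–acyl into a bicyclic enol and (E)-hex-2-enal; then C8–prenyl, C8–CH2 of the C10 chain, O1–C2 of the pyranone, and aryl–acyl.
- Enabling feature: in the carbocycle C4a–C5–C6–C7–C8–C8a, C6 sits unsubstituted between the C5 enol and the C7 ketone, and the CH(n-Pr)CH2CO2H it must carry maps onto C3 and C1 of hex-2-enoic acid, with C1 close enough to O5 to lactonise.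
- Forward order: phloroglucinol ring, acylation and iodination; pyranone ring by oxa-Michael closure; C10 chain (from (R)-limonene) joined by Negishi coupling; C6 blocked by bromine, dearomatising prenylation at C8, bromine removed; dihydropyranone ring by carbene catalysis; lactone opened.
- Stereochemistry: C2/C3 (cis, 2R,3S) from quinine-catalysed oxa-Michael addition with kinetic protonation; the chain centre from (R)-limonene; C8 from a chiral bisphosphine on palladium; the side-chain centre (S) from a chiral triazolium carbene.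

Key step: step 19

Assumption: quinine (step 6) is taken to give the 2R centre as it does with other o-(2-methylbut-2-enoyl)phenols, and the sense of the (R,R)-bisphosphine (step 17) is assigned by analogy; each catalyst has a commercial antipode (quinidine for quinine) that would be used if a first run showed the opposite sense. Both enantiomers of the triazolium (step 19) are commercial, and a first run settles the choice.

**Route**

Step 1
Reactants: 1 phloroglucinol
Product: 2 1,3,5-tris(methoxymethoxy)benzene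
Conditions: MOMCl (3.6 equiv), i-Pr2NEt, DMF–CH2Cl2, 0 °C → rt
Reagents that add atoms: chloromethyl methyl ether, COCCl
Why: O-alkylation of the three phenols by the hard alkoxymethyl chloride should give the tris-acetal, whose OCH2OMe groups later direct ortho-lithiation.

Step 2
Reactants: 3 tiglic acid
Product: 5 (E)-N-methoxy-N,2-dimethylbut-2-enamide, via tigloyl imidazolide 4 (not isolated)
Conditions: CDI, CH2Cl2, rt; then MeNH(OMe)·HCl, rt
Reagents that add atoms: N,O-dimethylhydroxylamine hydrochloride, CNOC.Cl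
Why: Amide formation through the acyl imidazolide is mild enough to leave the (E)-trisubstituted alkene unchanged.

Step 3
Reactants: 2 1,3,5-tris(methoxymethoxy)benzene; 5 (E)-N-methoxy-N,2-dimethylbut-2-enamide
Product: 7 (E)-2-methyl-1-[2,4,6-tris(methoxymethoxy)phenyl]but-2-en-1-one, via aryllithium 6 (not isolated)
Conditions: n-BuLi, THF, 0 °C; then 5, −78 → 0 °C; aq NH4Cl
Reagents that add atoms: none
Why: Directed ortho-metalation between two acetal oxygens gives the aryllithium, which should add once to the N-methoxy-N-methyl amide (acyl substitution through a chelated tetrahedral adduct that survives until quench), 1,2-addition being favoured at the α,β-disubstituted enamide.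

Step 4
Reactants: 7 (E)-2-methyl-1-[2,4,6-tris(methoxymethoxy)phenyl]but-2-en-1-one
Product: 8 (E)-1-[2-hydroxy-4,6-bis(methoxymethoxy)phenyl]-2-methylbut-2-en-1-one
Conditions: conc. aq HCl (cat.), MeOH–CH2Cl2, 0 °C → rt, stopped at the mono-phenol
Reagents that add atoms: none
Why: Acid-catalysed acetal cleavage should take first one of the two equivalent acetals ortho to the ketone (twisted and carbonyl-assisted), after which the hydrogen bond of the freed phenol to the carbonyl slows loss of the second.

Step 5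
Reactants: 8 (E)-1-[2-hydroxy-4,6-bis(methoxymethoxy)phenyl]-2-methylbut-2-en-1-one
Product: 9 (E)-1-[2-hydroxy-3-iodo-4,6-bis(methoxymethoxy)phenyl]-2-methylbut-2-en-1-one
Conditions: N-iodosuccinimide (1.05 equiv), CH2Cl2, 0 °C, dark
Reagents that add atoms: N-iodosuccinimide, O=C1CCC(=O)N1I
Why: Electrophilic aromatic iodination should go ortho to the free phenol, the less hindered of the two open ring positions (the other lies between two acetal ethers), which places the halide next to the oxygen that becomes O1.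

Step 6
Reactants: 9 (E)-1-[2-hydroxy-3-iodo-4,6-bis(methoxymethoxy)phenyl]-2-methylbut-2-en-1-one
Product: 10 (2R,3S)-8-iodo-5,7-bis(methoxymethoxy)-2,3-dimethylchroman-4-one (cis)
Conditions: (−)-quinine (0.2 equiv), chlorobenzene, rt
Reagents that add atoms: none
Why: Cinchona-alkaloid-catalysed intramolecular oxa-Michael addition (6-endo-trig) of the phenol to the (E)-enone should set C2 as R in the O–C bond-forming step under control of the bifunctional base, and kinetic protonation of the enol then places the C3 methyl cis (3S), as known for o-(2-methylbut-2-enoyl)phenols.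

Step 7
Reactants: 11 (R)-(+)-limonene
Product: 13 methyl (3R)-6-oxo-3-(prop-1-en-2-yl)heptanoate, via methoxy hydroperoxide 12 (not isolated)
Conditions: O3, CH2Cl2–MeOH, NaHCO3, Sudan red 7B as end-point dye, −78 °C; then Ac2O, Et3N, 0 °C → rt
Reagents that add atoms: ozone, [O-][O+]=O; methanol, CO
Why: Ozonolysis should cleave the electron-rich trisubstituted ring alkene before the isopropenyl group, methanol traps the carbonyl oxide at the CH terminus, and dehydration of the α-methoxy hydroperoxide gives the methyl ester while the limonene stereocentre is untouched.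

Step 8
Reactants: 13 methyl (3R)-6-oxo-3-(prop-1-en-2-yl)heptanoate
Product: 14 methyl (3R)-6-methyl-3-(prop-1-en-2-yl)hept-6-enoate
Conditions: Ph3PCH3Br, KOtBu, THF, 0 °C → rt
Reagents that add atoms: methyltriphenylphosphonium bromide, C[P+](c1ccccc1)(c1ccccc1)c1ccccc1.[Br-]
Why: Wittig methylenation should take the methyl ketone far faster than the ester, and the stereocentre, β to the ester, is not acidic.

Step 9
Reactants: 14 methyl (3R)-6-methyl-3-(prop-1-en-2-yl)hept-6-enoate
Product: 16 methyl (3S)-2-hydroxy-6-methyl-3-(prop-1-en-2-yl)hept-6-enoate (both C2 epimers), via sodium ester enolate 15 (not isolated)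
Conditions: NaN(SiMe3)2, THF, −78 °C; then trans-3-phenyl-2-(phenylsulfonyl)oxaziridine, −78 °C; aq NH4Cl
Reagents that add atoms: trans-3-phenyl-2-(phenylsulfonyl)oxaziridine, O=S(=O)(c1ccccc1)N1OC1c1ccccc1
Why: Enolate hydroxylation by the N-sulfonyloxaziridine should install the α-oxygen needed for a one-carbon excision, and the new carbinol centre is formed as a mixture that is destroyed in step 11.

Step 10
Reactants: 16 methyl (3S)-2-hydroxy-6-methyl-3-(prop-1-en-2-yl)hept-6-enoate
Product: 17 (3S)-6-methyl-3-(prop-1-en-2-yl)hept-6-ene-1,2-diol (both C2 epimers)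
Conditions: LiAlH4, Et2O, 0 °C
Reagents that add atoms: none
Why: Hydride reduction of the ester should give the 1,2-diol without touching the isolated alkenes.

Step 11
Reactants: 17 (3S)-6-methyl-3-(prop-1-en-2-yl)hept-6-ene-1,2-diol
Product: 19 (2S)-5-methyl-2-(prop-1-en-2-yl)hex-5-en-1-ol, via aldehyde 18 (not isolated)
Conditions: NaIO4 on silica gel, CH2Cl2, 0 °C; filter; then NaBH4, MeOH, 0 °C
Reagents that add atoms: none
Why: Periodate glycol cleavage excises C1, and immediate borohydride reduction of the α-branched β,γ-unsaturated aldehyde under near-neutral conditions should keep the allylic stereocentre from epimerising or moving into conjugation.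

Step 12
Reactants: 19 (2S)-5-methyl-2-(prop-1-en-2-yl)hex-5-en-1-ol
Product: 20 (3S)-3-(iodomethyl)-2,6-dimethylhepta-1,6-diene
Conditions: PPh3, I2, imidazole, CH2Cl2, 0 °C → rt
Reagents that add atoms: iodine, II
Why: Appel-type iodination should proceed by SN2 at the primary CH2 and leave the adjacent stereocentre alone.

Step 13
Reactants: 20 (3S)-3-(iodomethyl)-2,6-dimethylhepta-1,6-diene; 10 (2R,3S)-8-iodo-5,7-bis(methoxymethoxy)-2,3-dimethylchroman-4-one
Product: 22 (2R,3S)-5,7-bis(methoxymethoxy)-2,3-dimethyl-8-[(2R)-5-methyl-2-(prop-1-en-2-yl)hex-5-en-1-yl]chroman-4-one, via alkylzinc iodide 21 (not isolated)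
Conditions: 20, Zn dust (BrCH2CH2Br, Me3SiCl activation), LiCl, THF, 30 °C; then 10, Pd2(dba)3 (2.5 mol%), RuPhos (10 mol%), THF, rt
Reagents that add atoms: none
Why: Zinc insertion into the primary iodide and Negishi sp3–sp2 coupling under a bulky dialkylbiarylphosphine–palladium catalyst should outrun β-hydride elimination, and the base-free conditions spare the epimerisable cis C3 and the chain stereocentre.

Step 14
Reactants: 22 (2R,3S)-5,7-bis(methoxymethoxy)-2,3-dimethyl-8-[(2R)-5-methyl-2-(prop-1-en-2-yl)hex-5-en-1-yl]chroman-4-one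
Product: 23 (2R,3S)-5,7-dihydroxy-2,3-dimethyl-8-[(2R)-5-methyl-2-(prop-1-en-2-yl)hex-5-en-1-yl]chroman-4-one
Conditions: ZnBr2, n-PrSH, CH2Cl2, 0 °C, 10–15 min
Reagents that add atoms: none
Why: Lewis-acid acetal cleavage with thiol capture of the CH2 unit should remove both groups within minutes without protic acid, sparing the two 1,1-disubstituted alkenes and the cis-pyranone.

Step 15
Reactants: 23 (2R,3S)-5,7-dihydroxy-2,3-dimethyl-8-[(2R)-5-methyl-2-(prop-1-en-2-yl)hex-5-en-1-yl]chroman-4-one
Product: 24 (2R,3S)-6-bromo-5,7-dihydroxy-2,3-dimethyl-8-[(2R)-5-methyl-2-(prop-1-en-2-yl)hex-5-en-1-yl]chroman-4-one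
Conditions: N-bromosuccinimide (1.0 equiv), CH2Cl2–THF, −78 °C
Reagents that add atoms: N-bromosuccinimide, O=C1CCC(=O)N1Br
Why: Electrophilic aromatic bromination at C6, the only free ring carbon of the highly activated dihydroxyarene, should be much faster than any reaction with the alkenes at −78 °C and blocks C6 for the next step.

Step 16
Reactants: 25 3-methylbut-2-en-1-ol (prenol)
Product: 26 tert-butyl 3-methylbut-2-en-1-yl carbonate
Conditions: Boc2O, DMAP (10 mol%), CH2Cl2, 0 °C → rt
Reagents that add atoms: di-tert-butyl dicarbonate, CC(C)(C)OC(=O)OC(=O)OC(C)(C)C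
Why: DMAP-catalysed O-acylation of the allylic alcohol gives the mixed carbonate, an ionisable prenyl donor that releases its own base.

Step 17
Reactants: 24 (2R,3S)-6-bromo-5,7-dihydroxy-2,3-dimethyl-8-[(2R)-5-methyl-2-(prop-1-en-2-yl)hex-5-en-1-yl]chroman-4-one; 26 tert-butyl 3-methylbut-2-en-1-yl carbonate
Product: 27 (2R,3S,8R)-6-bromo-5-hydroxy-2,3-dimethyl-8-(3-methylbut-2-en-1-yl)-8-[(2R)-5-methyl-2-(prop-1-en-2-yl)hex-5-en-1-yl]-2,3-dihydro-4H-chromene-4,7(8H)-dione
Conditions: Pd2(dba)3·CHCl3 (2.5 mol%), (R,R)-DACH-phenyl bisphosphine [N,N'-((1R,2R)-cyclohexane-1,2-diyl)bis(2-(diphenylphosphino)benzamide)] (7.5 mol%), 26 (1.3 equiv), THF, 0 °C → rt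
Reagents that add atoms: none
Why: In this Tsuji–Trost allylic alkylation with dearomatisation the zerovalent palladium–bisphosphine complex ionises the carbonate to a dimethylallyl palladium cation and tert-butoxide, the phenoxide of 24 should attack the CH2 terminus through C8 because bromine crowds and deactivates C6 and O-prenyl ethers re-ionise, and the chiral pocket of the ligand selects the face of C8 so that the quaternary centre forms as 8R.

Step 18
Reactants: 27 (2R,3S,8R)-6-bromo-5-hydroxy-2,3-dimethyl-8-(3-methylbut-2-en-1-yl)-8-[(2R)-5-methyl-2-(prop-1-en-2-yl)hex-5-en-1-yl]-2,3-dihydro-4H-chromene-4,7(8H)-dione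
Product: 28 (2R,3S,8R)-5-hydroxy-2,3-dimethyl-8-(3-methylbut-2-en-1-yl)-8-[(2R)-5-methyl-2-(prop-1-en-2-yl)hex-5-en-1-yl]-2,3-dihydro-4H-chromene-4,7(8H)-dione
Conditions: Zn dust, AcOH, THF, 0 °C
Reagents that add atoms: none
Why: Reductive dehalogenation of the 2-bromo-1,3-dicarbonyl unit by zinc (zinc enolate, then protonation) should free C6 without touching alkenes or stereocentres.

Step 19
Reactants: 28 (2R,3S,8R)-5-hydroxy-2,3-dimethyl-8-(3-methylbut-2-en-1-yl)-8-[(2R)-5-methyl-2-(prop-1-en-2-yl)hex-5-en-1-yl]-2,3-dihydro-4H-chromene-4,7(8H)-dione; 29 (E)-hex-2-enal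
Product: 30 enol δ-lactone, (4S,6R,8R,9S)-8,9-dimethyl-6-(3-methylbut-2-en-1-yl)-6-[(2R)-5-methyl-2-(prop-1-en-2-yl)hex-5-en-1-yl]-4-propyl-3,4,8,9-tetrahydro-2H-pyrano[2,3-f]chromene-2,5,10(6H)-trione (28 with (S)-CH(n-Pr)CH2C(=O) joining C6 to the oxygen on C5)
Conditions: 29 (1.5 equiv), cis-2-mesityl-5a,10b-dihydro-4H,6H-indeno[2,1-b][1,2,4]triazolo[4,3-d][1,4]oxazin-2-ium chloride (15 mol%, whichever enantiomer leads to the 4S lactone), i-Pr2NEt (20 mol%), 3,3',5,5'-tetra-tert-butyldiphenoquinone (1.2 equiv), 4 Å molecular sieves, toluene, rt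
Reagents that add atoms: none
Why: The carbene adds to the enal, the acyl anion equivalent is oxidised by the diphenoquinone to the (E)-hex-2-enoyl azolium, and C6 of enol 28 bonds to its β-carbon (directly, or by O-acylation and [3,3] shift); protonation of the azolium enolate and attack of the C5 enol oxygen on the acyl azolium then release the carbene. The closest known reaction is the oxidative carbene-catalysed [3+3] annulation of enals with cyclic 1,3-diketones and other stable enols to 3,4-dihydropyran-2-ones. The lactone ring closes by 6-exo-trig acyl substitution at the acyl azolium carbon. The new stereocentre (4S in the lactone, C3 of the hexanoic acid later) is set by the aminoindanol-derived triazolium, whose indane wall shields one face of the enoyl azolium, while C8 lies four bonds away and should have little say. Site selectivity is needed and is secured because no other carbon of the triketone carries a hydrogen between two oxygenated carbons, and closure on the C7 oxygen in place of O5 would give an isomer that opens to the same acid in step 20. The isolated alkenes and the pyranone ring should be inert to carbene and quinone.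

Step 20
Reactants: 30 enol δ-lactone
Product: 31 (3S)-3-[(2R,3S,8R)-5-hydroxy-2,3-dimethyl-8-(3-methylbut-2-en-1-yl)-8-[(2R)-5-methyl-2-(prop-1-en-2-yl)hex-5-en-1-yl]-4,7-dioxo-3,4,7,8-tetrahydro-2H-chromen-6-yl]hexanoic acid
Conditions: LiOH·H2O, THF–H2O (3:1), 0 °C; then 1 M HCl to pH 3
Reagents that add atoms: lithium hydroxide, [Li+].[OH-]
Why: Lactone hydrolysis by hydroxide at the activated enol ester should give the carboxylate and the delocalised triketone enolate, whose charge shields the C3 proton of the pyranone from removal, and mild acidification then gives the acid.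

**Compound list**

1 | phloroglucinol | Oc1cc(O)cc(O)c1 | starting material
2 | 1,3,5-tris(methoxymethoxy)benzene | COCOc1cc(OCOC)cc(OCOC)c1 | intermediate
3 | tiglic acid, (E)-2-methylbut-2-enoic acid | C/C=C(\C)C(=O)O | starting material
4 | (E)-1-(1H-imidazol-1-yl)-2-methylbut-2-en-1-one (tigloyl imidazolide) | C/C=C(\C)C(=O)n1ccnc1 | intermediate
5 | (E)-N-methoxy-N,2-dimethylbut-2-enamide | C/C=C(\C)C(=O)N(C)OC | intermediate
6 | [2,4,6-tris(methoxymethoxy)phenyl]lithium | [Li]c1c(OCOC)cc(OCOC)cc1OCOC | intermediate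
7 | (E)-2-methyl-1-[2,4,6-tris(methoxymethoxy)phenyl]but-2-en-1-one | C/C=C(\C)C(=O)c1c(OCOC)cc(OCOC)cc1OCOC | intermediate
8 | (E)-1-[2-hydroxy-4,6-bis(methoxymethoxy)phenyl]-2-methylbut-2-en-1-one | C/C=C(\C)C(=O)c1c(O)cc(OCOC)cc1OCOC | intermediate
9 | (E)-1-[2-hydroxy-3-iodo-4,6-bis(methoxymethoxy)phenyl]-2-methylbut-2-en-1-one | C/C=C(\C)C(=O)c1c(O)c(I)c(OCOC)cc1OCOC | intermediate
10 | (2R,3S)-8-iodo-5,7-bis(methoxymethoxy)-2,3-dimethylchroman-4-one | COCOc1cc(OCOC)c2c(c1I)O[C@H](C)[C@H](C)C2=O | intermediate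
11 | (R)-(+)-limonene, (4R)-1-methyl-4-(prop-1-en-2-yl)cyclohex-1-ene | CC1=CC[C@@H](CC1)C(C)=C | starting material
12 | (5R)-7-hydroperoxy-7-methoxy-5-(prop-1-en-2-yl)heptan-2-one (C7 epimers) | COC(OO)C[C@@H](CCC(C)=O)C(C)=C | intermediate
13 | methyl (3R)-6-oxo-3-(prop-1-en-2-yl)heptanoate | COC(=O)C[C@@H](CCC(C)=O)C(C)=C | intermediate
14 | methyl (3R)-6-methyl-3-(prop-1-en-2-yl)hept-6-enoate | COC(=O)C[C@@H](CCC(C)=C)C(C)=C | intermediate
15 | sodium enolate of 14 | COC([O-])=C[C@@H](CCC(C)=C)C(C)=C.[Na+] | intermediate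
16 | methyl (3S)-2-hydroxy-6-methyl-3-(prop-1-en-2-yl)hept-6-enoate (C2 epimers) | COC(=O)C(O)[C@@H](CCC(C)=C)C(C)=C | intermediate
17 | (3S)-6-methyl-3-(prop-1-en-2-yl)hept-6-ene-1,2-diol (C2 epimers) | OCC(O)[C@@H](CCC(C)=C)C(C)=C | intermediate
18 | (2S)-5-methyl-2-(prop-1-en-2-yl)hex-5-enal | O=C[C@@H](CCC(C)=C)C(C)=C | intermediate
19 | (2S)-5-methyl-2-(prop-1-en-2-yl)hex-5-en-1-ol | OC[C@@H](CCC(C)=C)C(C)=C | intermediate
20 | (3S)-3-(iodomethyl)-2,6-dimethylhepta-1,6-diene | IC[C@@H](CCC(C)=C)C(C)=C | intermediate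
21 | [(2S)-5-methyl-2-(prop-1-en-2-yl)hex-5-en-1-yl]zinc iodide | I[Zn]C[C@@H](CCC(C)=C)C(C)=C | intermediate
22 | (2R,3S)-5,7-bis(methoxymethoxy)-2,3-dimethyl-8-[(2R)-5-methyl-2-(prop-1-en-2-yl)hex-5-en-1-yl]chroman-4-one | COCOc1cc(OCOC)c2c(c1C[C@@H](CCC(C)=C)C(C)=C)O[C@H](C)[C@H](C)C2=O | intermediate
23 | (2R,3S)-5,7-dihydroxy-2,3-dimethyl-8-[(2R)-5-methyl-2-(prop-1-en-2-yl)hex-5-en-1-yl]chroman-4-one | Oc1cc(O)c2c(c1C[C@@H](CCC(C)=C)C(C)=C)O[C@H](C)[C@H](C)C2=O | intermediate
24 | (2R,3S)-6-bromo-5,7-dihydroxy-2,3-dimethyl-8-[(2R)-5-methyl-2-(prop-1-en-2-yl)hex-5-en-1-yl]chroman-4-one | Oc1c(Br)c(O)c2c(c1C[C@@H](CCC(C)=C)C(C)=C)O[C@H](C)[C@H](C)C2=O | intermediate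
25 | 3-methylbut-2-en-1-ol (prenol) | CC(C)=CCO | starting material
26 | tert-butyl 3-methylbut-2-en-1-yl carbonate | CC(C)=CCOC(=O)OC(C)(C)C | intermediate
27 | (2R,3S,8R)-6-bromo-5-hydroxy-2,3-dimethyl-8-(3-methylbut-2-en-1-yl)-8-[(2R)-5-methyl-2-(prop-1-en-2-yl)hex-5-en-1-yl]-2,3-dihydro-4H-chromene-4,7(8H)-dione | C=C(C)CC[C@H](C[C@@]1(CC=C(C)C)C(=O)C(Br)=C(O)C2=C1O[C@H](C)[C@H](C)C2=O)C(=C)C | intermediate
28 | (2R,3S,8R)-5-hydroxy-2,3-dimethyl-8-(3-methylbut-2-en-1-yl)-8-[(2R)-5-methyl-2-(prop-1-en-2-yl)hex-5-en-1-yl]-2,3-dihydro-4H-chromene-4,7(8H)-dione | C=C(C)CC[C@H](C[C@@]1(CC=C(C)C)C(=O)C=C(O)C2=C1O[C@H](C)[C@H](C)C2=O)C(=C)C | intermediate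
29 | (E)-hex-2-enal | CCC/C=C/C=O | starting material
30 | (4S,6R,8R,9S)-8,9-dimethyl-6-(3-methylbut-2-en-1-yl)-6-[(2R)-5-methyl-2-(prop-1-en-2-yl)hex-5-en-1-yl]-4-propyl-3,4,8,9-tetrahydro-2H-pyrano[2,3-f]chromene-2,5,10(6H)-trione (enol δ-lactone of 31) | C=C(C)CC[C@H](C[C@@]1(CC=C(C)C)C(=O)C3=C(OC(=O)C[C@@H]3CCC)C2=C1O[C@H](C)[C@H](C)C2=O)C(=C)C | intermediate
31 | (3S)-3-[(2R,3S,8R)-5-hydroxy-2,3-dimethyl-8-(3-methylbut-2-en-1-yl)-8-[(2R)-5-methyl-2-(prop-1-en-2-yl)hex-5-en-1-yl]-4,7-dioxo-3,4,7,8-tetrahydro-2H-chromen-6-yl]hexanoic acid | C=C(C)CC[C@H](C[C@@]1(CC=C(C)C)C(=O)C([C@@H](CCC)CC(=O)O)=C(O)C2=C1O[C@H](C)[C@H](C)C2=O)C(=C)C | target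

**Totals**

Total step count: 20.
Longest linear sequence: 13 steps (from 11 through steps 7–15 and 17–20); the branch from phloroglucinol is 12 steps.

**Steps most likely to fail**

Step 17. The prenyl unit may be delivered to oxygen or to the bromine-bearing C6, face selection at C8 may be weak if ligand and substrate are mismatched, and the catalyst may be lost by insertion into a C–Br bond. Fallback: set out from 24 and alkylate without palladium. Double deprotonation with LiN(SiMe3)2 in THF at −78 °C and addition of prenyl bromide should give C8 prenylation as a pair of epimers, 27 and the (2R,3S,8S)-epimer of 27 F1. These are separated by chromatography, and 27 re-enters the route at step 18.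

Step 19. Addition of the chelated, hindered enol to the acyl azolium may be slow, so that simple O-acylation or oxidation of the enal without C–C bond formation takes over, or face selection may drop in a mismatched pairing with C8. Fallback: set out from 28 and generate the same unsaturated acyl electrophile without carbene or oxidant. (E)-Hex-2-enoic acid, pivaloyl chloride and i-Pr2NEt in CH2Cl2 give, in the flask, (E)-hex-2-enoic pivalic anhydride F2. A chiral isothiourea (HyperBTM, 10 mol%) converts it into the α,β-unsaturated acyl ammonium ion, which should undergo the same C6 Michael addition and O5 lactonisation with 28. The fallback returns to the route at 30.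

Step 14. The Lewis acid may trigger addition of the C7 phenol or of the thiol to the nearby isopropenyl group, or cis-to-trans epimerisation at C3. Fallback: change the protecting group before the acid-sensitive chain arrives. From 10, HCl in MeOH (no alkene present) gives (2R,3S)-5,7-dihydroxy-8-iodo-2,3-dimethylchroman-4-one F3. Ac2O, pyridine and DMAP give (2R,3S)-8-iodo-2,3-dimethyl-4-oxochromane-5,7-diyl diacetate F4. Negishi coupling with 21 under the conditions of step 13 gives (2R,3S)-2,3-dimethyl-8-[(2R)-5-methyl-2-(prop-1-en-2-yl)hex-5-en-1-yl]-4-oxochromane-5,7-diyl diacetate F5. Brief K2CO3 in MeOH at 0 °C removes the acetates by transesterification and returns to the route at 23.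

**Further compounds**

F1 | step 17 | (2R,3S,8S)-6-bromo-5-hydroxy-2,3-dimethyl-8-(3-methylbut-2-en-1-yl)-8-[(2R)-5-methyl-2-(prop-1-en-2-yl)hex-5-en-1-yl]-2,3-dihydro-4H-chromene-4,7(8H)-dione | C=C(C)CC[C@H](C[C@]1(CC=C(C)C)C(=O)C(Br)=C(O)C2=C1O[C@H](C)[C@H](C)C2=O)C(=C)C
F2 | step 19 | (E)-hex-2-enoic pivalic anhydride | CCC/C=C/C(=O)OC(=O)C(C)(C)C
F3 | step 14 | (2R,3S)-5,7-dihydroxy-8-iodo-2,3-dimethylchroman-4-one | Oc1cc(O)c2c(c1I)O[C@H](C)[C@H](C)C2=O
F4 | step 14 | (2R,3S)-8-iodo-2,3-dimethyl-4-oxochromane-5,7-diyl diacetate | CC(=O)Oc1cc(OC(C)=O)c2c(c1I)O[C@H](C)[C@H](C)C2=O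
F5 | step 14 | (2R,3S)-2,3-dimethyl-8-[(2R)-5-methyl-2-(prop-1-en-2-yl)hex-5-en-1-yl]-4-oxochromane-5,7-diyl diacetate | CC(=O)Oc1cc(OC(C)=O)c2c(c1C[C@@H](CCC(C)=C)C(C)=C)O[C@H](C)[C@H](C)C2=O
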